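**Plan**

1. Retrosynthesis: the phenol is first masked as its acetate. The C3–C4 bond of the acyl chain (C1 = ester carbonyl carbon) is then cut into two carboxylic acids: octatriacontanoic acid, whose CO2H is lost so that its C37 alkyl becomes C4–C40, and the succinic half-ester of O-acetyltyrosol, whose free CO2H is lost so that its CH2CH2C(=O)O becomes C3–C1.
2. The C38 acid is cut at C16–C17 into 1-bromodocosane and 16-bromohexadecanoic acid. The half-ester is cut at the ester C–O bond into succinic anhydride and 4-(2-hydroxyethyl)phenyl acetate.
3. Forward: C22 + C16 give the C38 acid; tyrosol is acetylated on the phenol and succinylated on the primary alcohol; an anodic decarboxylative cross-coupling joins the C37 chain to the three-carbon ester unit; the aryl acetate is then removed.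
4. Enabling feature: C3 and C4 are unbranched, heteroatom-free CH2 groups of a polymethylene chain, with C3 β to the ester carbonyl C1. Each can therefore come from a primary alkyl radical made by loss of CO2 from a carboxylate. The only other oxidisable unit, the para-oxygenated benzene ring, is made electron-poor as its acetate.
5. Stereochemistry: the target has no stereocentre and no stereogenic double bond, so nothing has to be set.

Key step: step 4

Remark: the target is achiral, so the request for a single enantiomer needs no action; the acyl chain is taken as the unbranched C40 (tetracontanoyl) chain written in the SMILES.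

**Step 1**
Reactants: 1 1-bromodocosane; 2 16-bromohexadecanoic acid
Product: 5 octatriacontanoic acid, via docosylmagnesium bromide 3 (not isolated), via chloromagnesium 16-bromohexadecanoate 4 (not isolated)
Conditions: 1 (1.3 equiv), Mg, THF, 50 °C; separately 2, MeMgCl (1.0 equiv), THF, −20 °C; combine, Li2CuCl4 (3 mol %), −20 °C to rt; aq. HCl; recrystallisation from toluene
Reagents that add atoms: none
Why: Copper-catalysed cross-coupling of a primary alkyl Grignard reagent with a primary alkyl bromide (Kochi coupling) should join the C22 and C16 pieces at C16–C17, the carboxyl group riding through as its chloromagnesium salt, which is inert to the Grignard reagent at low temperature.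

**Step 2**
Reactants: 6 4-(2-hydroxyethyl)phenol (tyrosol)
Product: 7 4-(2-hydroxyethyl)phenyl acetate
Conditions: NaOH (1.0 equiv), H2O, 0 °C; Ac2O (1.05 equiv), 10 min; extraction
Reagents that add atoms: acetic anhydride, CC(=O)OC(C)=O
Why: Schotten–Baumann-type acetylation in cold aqueous alkali should be selective for the phenol, since only the phenol (pKa about 10) is ionised and the phenoxide outcompetes the neutral primary alcohol and water for the anhydride; the acetate makes the ring electron-poor enough for the anodic step.

**Step 3**
Reactants: 7 4-(2-hydroxyethyl)phenyl acetate; 8 succinic anhydride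
Product: 9 4-{2-[4-(acetyloxy)phenyl]ethoxy}-4-oxobutanoic acid
Conditions: 8 (1.5 equiv), pyridine, 40 °C; cold 1 M HCl/EtOAc work-up
Reagents that add atoms: none
Why: Ring-opening alcoholysis of a cyclic anhydride by the only free hydroxyl group should give the hydrogen succinate directly, an addition with no co-product that stops at the monoester because the new carboxyl group is not an acylating agent.

**Step 4**
Reactants: 5 octatriacontanoic acid; 9 4-{2-[4-(acetyloxy)phenyl]ethoxy}-4-oxobutanoic acid
Product: 10 2-[4-(acetyloxy)phenyl]ethyl tetracontanoate
Conditions: 5 (1 equiv), 9 (6 equiv), KOH (10 mol % of total CO2H, premixed with the acids), acetone, 50 °C, undivided cell, RVC anode and cathode, rapid alternating polarity (50 ms), 6 V; chromatography (warm hexane/CHCl3)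
Reagents that add atoms: none
Why: In this Kolbe anodic cross-coupling both carboxylates are oxidised at the anode, lose CO2 and give the primary heptatriacontyl radical and the 2-(alkoxycarbonyl)ethyl radical, which should combine at the electrode surface to form the C3–C4 bond. The closest known reaction type is the mixed Kolbe electrolysis of a long-chain fatty acid with an alkyl hydrogen succinate (Crum Brown–Walker chain extension), the classical way to lengthen a fatty acid by an ester-terminated segment. No ring is closed and no stereocentre is formed. Cross-coupling over homo-coupling is needed and is secured statistically by the six-fold excess of the cheap half-ester 9, so that nearly every C37 radical should meet a succinate-derived radical; the symmetrical by-products (the C74 alkane and the adipate diester) differ widely in polarity from 10. Radical coupling rather than further oxidation to a cation is needed and is secured by both radicals being primary, with no α-heteroatom or α-branch. The arene must stay intact, which is secured by the acetate on the ring oxygen (it raises the oxidation potential of the ring) and by the polarity switching, which limits over-oxidation; the alkyl ester and the aryl acetate should be inert in acetone buffered by the excess acid.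

**Step 5**
Reactants: 10 2-[4-(acetyloxy)phenyl]ethyl tetracontanoate
Product: 11 2-(4-hydroxyphenyl)ethyl tetracontanoate
Conditions: pyrrolidine (2 equiv), THF, 40 °C; dilute HCl wash; recrystallisation
Reagents that add atoms: none
Why: Aminolysis of an aryl ester should be selective because phenoxide is a far better leaving group than the alkoxide of the long-chain alkyl ester, so the secondary amine should remove only the phenolic acetate.

**Compound list**

1 | 1-bromodocosane | CCCCCCCCCCCCCCCCCCCCCCBr | starting material
2 | 16-bromohexadecanoic acid | OC(=O)CCCCCCCCCCCCCCCBr | starting material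
3 | docosylmagnesium bromide | CCCCCCCCCCCCCCCCCCCCCC[Mg]Br | intermediate
4 | chloromagnesium 16-bromohexadecanoate | BrCCCCCCCCCCCCCCCC(=O)O[Mg]Cl | intermediate
5 | octatriacontanoic acid | CCCCCCCCCCCCCCCCCCCCCCCCCCCCCCCCCCCCCC(=O)O | intermediate
6 | 4-(2-hydroxyethyl)phenol (tyrosol) | OCCc1ccc(O)cc1 | starting material
7 | 4-(2-hydroxyethyl)phenyl acetate | CC(=O)Oc1ccc(CCO)cc1 | intermediate
8 | succinic anhydride | O=C1CCC(=O)O1 | starting material
9 | 4-{2-[4-(acetyloxy)phenyl]ethoxy}-4-oxobutanoic acid | OC(=O)CCC(=O)OCCc1ccc(OC(C)=O)cc1 | intermediate
10 | 2-[4-(acetyloxy)phenyl]ethyl tetracontanoate | CCCCCCCCCCCCCCCCCCCCCCCCCCCCCCCCCCCCCCCC(=O)OCCc1ccc(OC(C)=O)cc1 | intermediate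
11 | 2-(4-hydroxyphenyl)ethyl tetracontanoate | CCCCCCCCCCCCCCCCCCCCCCCCCCCCCCCCCCCCCCCC(=O)OCCc1ccc(O)cc1 | target

**Step count and risks**

Total step count: 5. Longest linear sequence: 4 steps (6 to 7 to 9 to 10 to 11).

Steps most likely to fail:

1. Step 4. The very poorly soluble acid 5 may be under-represented at the anode, so that homo-coupling of 9 dominates and conversion of 5 stalls; anodic oxidation of the arene may also foul the electrode. The fallback sets out from 5 and 7 and comes back at 10. Acid 5 would be condensed with N-hydroxyphthalimide (N,N'-diisopropylcarbodiimide, DMAP cat., warm THF/CH2Cl2) to the redox-active ester 1,3-dioxoisoindolin-2-yl octatriacontanoate F1. Alcohol 7 would be acylated with acryloyl chloride and Et3N (CH2Cl2, 0 °C) to 2-[4-(acetyloxy)phenyl]ethyl prop-2-enoate F2. A reductive decarboxylative Giese addition of F1 to F2 (Ru(bpy)3(PF6)2 cat., Hantzsch ester, iPr2NEt, THF/CH2Cl2, 40 °C, blue LEDs) should form the same C3–C4 bond without a statistical partner and give 10.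

2. Step 1. Wurtz-type homo-coupling during Grignard formation and precipitation of the long-chain organomagnesium species at −20 °C may leave the coupling incomplete. The fallback sets out from 2 and comes back at 5. Heating 2 with PPh3 (MeCN, reflux) should give (15-carboxypentadecyl)triphenylphosphonium bromide F3. Double deprotonation (NaHMDS, 2.1 equiv, THF, −20 °C) and Wittig olefination with commercial docosanal should give (16Z)-octatriacont-16-enoic acid F4. Hydrogenation (H2, Pd/C, THF/EtOAc, 50 °C) should then give 5.

3. Step 5. If the poorly soluble ester 10 needs forcing, chemoselectivity may be lost through aminolysis or transesterification of the long-chain ester linkage, or conversion may remain incomplete. The fallback sets out from 10 and comes back at 11. Full saponification (KOH, EtOH/THF/H2O, reflux; then HCl) should give tetracontanoic acid F5. Mitsunobu esterification of F5 with tyrosol 6 (PPh3, DIAD, THF, 40 °C) should acylate only the primary alcohol, because the carboxylic acid rather than the phenol acts as the acidic partner, and give 11.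

**Further compounds**

F1 | step 4 | 1,3-dioxoisoindolin-2-yl octatriacontanoate | CCCCCCCCCCCCCCCCCCCCCCCCCCCCCCCCCCCCCC(=O)ON1C(=O)c2ccccc2C1=O
F2 | step 4 | 2-[4-(acetyloxy)phenyl]ethyl prop-2-enoate | C=CC(=O)OCCc1ccc(OC(C)=O)cc1
F3 | step 1 | (15-carboxypentadecyl)triphenylphosphonium bromide | OC(=O)CCCCCCCCCCCCCCC[P+](c1ccccc1)(c1ccccc1)c1ccccc1.[Br-]
F4 | step 1 | (16Z)-octatriacont-16-enoic acid | CCCCCCCCCCCCCCCCCCCCC/C=C\CCCCCCCCCCCCCCC(=O)O
F5 | step 5 | tetracontanoic acid | CCCCCCCCCCCCCCCCCCCCCCCCCCCCCCCCCCCCCCCC(=O)O
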